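**Plan**

1. Feature: in the cyclohexanone ring C1–C6 the tertiary α-ketol C1(OH)(C7H2OBz)–C2(=O) is the ketol isomer of a 1-acylcyclopentanol with ring C2–C3–C4–C5–C6, carbinol C2 and exocyclic ketone C1. The central retrosynthetic move therefore cuts the ring bond C1–C6 and re-forms C2–C6.
2. Before that cut the silyl ethers on O4 and O6 are put back. After it the cyclopentane is cut at O–C2/O–C6 (syn-dihydroxylation of a C2=C6 alkene), at O=C1/O–C7 (oxidative benzoyloxylation of an ethynyl group), at O–C5 (benzoylation after ketone reduction) and at C1–C2 (acetylide addition to a cyclopentenone).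
3. Forward: the five-membered ring is bought as (R)-4-silyloxycyclopentenone, the two-carbon chain C1–C7 is joined first, the oxygens at C5, C1/C7 and C2/C6 follow, and the six-membered ring appears only in the ring enlargement.
4. Stereochemistry: C4 comes from the starting enone; C5 from hydride attack anti to the C4 silyloxy group; C2 and C6 together from osmylation anti to the C4 and C5 oxygens; C1 by transfer from C2 through an aluminium chelate, with C6 migrating with retention.

Key step: step 8

Remark: the atom labels C1–C7 of the target (C1 quaternary carbinol, C2 ketone, C3 CH2, C4 CHOH, C5 CHOBz, C6 CHOH, C7 CH2OBz) are kept for every intermediate; Bz = benzoyl, TBS = tert-butyldimethylsilyl.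

**Route**

Step 1
Reactants: 1 (R)-4-[(tert-butyldimethylsilyl)oxy]cyclopent-2-en-1-one; 2 ethynylmagnesium bromide
Product: 3 (1S,4R)-4-[(tert-butyldimethylsilyl)oxy]-1-ethynylcyclopent-2-en-1-ol (expected major epimer, ethynyl trans to the silyloxy group; the 1R epimer is carried along)
Conditions: HC≡CMgBr (1.3 equiv), THF, −78 → 0 °C; aq. NH4Cl
Reagents that add atoms: none
Why: Alkynyl Grignard reagents add 1,2 to cyclopentenones and are too weakly basic to enolise the ketone and expel the β-silyloxy group; attack should occur mainly anti to the C4 silyloxy group, but the new carbinol centre at C2 is erased in step 2, so the epimer ratio is of no consequence.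

Step 2
Reactants: 3 (1S,4R)-4-[(tert-butyldimethylsilyl)oxy]-1-ethynylcyclopent-2-en-1-ol
Product: 4 (5R)-5-[(tert-butyldimethylsilyl)oxy]-3-ethynylcyclopent-2-en-1-one
Conditions: pyridinium chlorochromate (2 equiv), 4 Å molecular sieves, CH2Cl2, rt
Reagents that add atoms: none
Why: Dauben–Babler oxidative 1,3-transposition of a tertiary allylic alcohol: the hexavalent chromium reagent esterifies the C2 hydroxyl, the oxygen is relayed to C5 by an allylic [3,3] shift and the secondary position is oxidised, which gives the β-ethynyl enone and leaves C4 untouched.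

Step 3
Reactants: 4 (5R)-5-[(tert-butyldimethylsilyl)oxy]-3-ethynylcyclopent-2-en-1-one
Product: 5 (1S,5R)-5-[(tert-butyldimethylsilyl)oxy]-3-ethynylcyclopent-2-en-1-ol
Conditions: NaBH4, CeCl3·7H2O, MeOH, −78 °C
Reagents that add atoms: none
Why: Luche 1,2-reduction of the enone; hydride should add to the C5 carbonyl from the face opposite to the neighbouring C4 silyloxy group, which sets C5 (S) with the hydroxyl cis to the C4 oxygen, as the cis C4/C5 pair of the target requires.

Step 4
Reactants: 5 (1S,5R)-5-[(tert-butyldimethylsilyl)oxy]-3-ethynylcyclopent-2-en-1-ol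
Product: 6 (1S,5R)-5-[(tert-butyldimethylsilyl)oxy]-3-ethynylcyclopent-2-en-1-yl benzoate
Conditions: BzCl, pyridine, DMAP (cat.), CH2Cl2, 0 °C → rt
Reagents that add atoms: benzoyl chloride, O=C(Cl)c1ccccc1
Why: DMAP-catalysed acylation of the secondary allylic alcohol with retention at C5; the benzoate is placed now, while its neighbours are an alkene carbon and a silyl ether, so that no free hydroxyl is available for acyl migration.

Step 5
Reactants: 6 (1S,5R)-5-[(tert-butyldimethylsilyl)oxy]-3-ethynylcyclopent-2-en-1-yl benzoate; 7 benzoic acid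
Product: 8 2-[(3S,4R)-3-(benzoyloxy)-4-[(tert-butyldimethylsilyl)oxy]cyclopent-1-en-1-yl]-2-oxoethyl benzoate
Conditions: PhCO2H (1.5 equiv), 8-methylquinoline N-oxide (1.3 equiv), [di(1-adamantyl)(2-morpholinophenyl)phosphine]AuNTf2 (5 mol%), PhCl, rt
Reagents that add atoms: 8-methylquinoline N-oxide, Cc1cccc2ccc[n+]([O-])c12
Why: Oxidative gold catalysis: the N-oxide delivers oxygen to the internal carbon C1 of the gold-activated terminal alkyne, and the α-oxo gold carbene thus formed at C7 inserts into the O–H bond of benzoic acid, a transformation established for terminal alkynes with P,N-ligated monovalent gold, which should give the benzoyloxymethyl ketone in one operation.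

Step 6
Reactants: 8 2-[(3S,4R)-3-(benzoyloxy)-4-[(tert-butyldimethylsilyl)oxy]cyclopent-1-en-1-yl]-2-oxoethyl benzoate
Product: 9 2-[(1R,2S,3S,4R)-3-(benzoyloxy)-4-[(tert-butyldimethylsilyl)oxy]-1,2-dihydroxycyclopentyl]-2-oxoethyl benzoate
Conditions: OsO4 (5 mol%), NMO, citric acid, t-BuOH/H2O, rt
Reagents that add atoms: N-methylmorpholine N-oxide, C[N+]1([O-])CCOCC1; water, O
Why: Upjohn syn-dihydroxylation of the trisubstituted enone alkene (citric acid keeps osmate hydrolysis fast for the electron-poor alkene); OsO4 should approach the face opposite to the C5 benzoate and the C4 silyl ether, which sets C2 and C6 together with both new hydroxyls trans to the C5 oxygen.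

Step 7
Reactants: 9 2-[(1R,2S,3S,4R)-3-(benzoyloxy)-4-[(tert-butyldimethylsilyl)oxy]-1,2-dihydroxycyclopentyl]-2-oxoethyl benzoate
Product: 10 2-[(1R,2S,3R,4R)-3-(benzoyloxy)-2,4-bis[(tert-butyldimethylsilyl)oxy]-1-hydroxycyclopentyl]-2-oxoethyl benzoate
Conditions: TBSOTf (1.1 equiv), 2,6-lutidine, CH2Cl2, −78 °C
Reagents that add atoms: tert-butyldimethylsilyl trifluoromethanesulfonate, CC(C)(C)[Si](C)(C)OS(=O)(=O)C(F)(F)F
Why: A silyl triflate with a hindered pyridine base silylates the secondary C6 hydroxyl much faster than the tertiary C2 hydroxyl, which is hindered, deactivated by the adjacent ketone and must stay free for step 8.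

Step 8
Reactants: 10 2-[(1R,2S,3R,4R)-3-(benzoyloxy)-2,4-bis[(tert-butyldimethylsilyl)oxy]-1-hydroxycyclopentyl]-2-oxoethyl benzoate
Product: 11 [(1S,2S,3R,4R)-3-(benzoyloxy)-2,4-bis[(tert-butyldimethylsilyl)oxy]-1-hydroxy-6-oxocyclohexyl]methyl benzoate
Conditions: Al(OtBu)3 (1.5 equiv), toluene, 80 °C; aq. potassium sodium tartrate
Reagents that add atoms: none
Why: The tertiary C2 hydroxyl exchanges onto aluminium, the same metal binds the C1 carbonyl oxygen in a five-membered chelate (O1 syn to O2), and as the C2–O bond becomes the new carbonyl the ring bond C2–C6 slides suprafacially onto C1 (α-ketol or acyloin rearrangement). The closest known reaction type is the aluminium-alkoxide-mediated D-homoannulation of 17-hydroxy-20-keto steroids and the conversion of 1-acylcyclopentanols into 2-alkyl-2-hydroxycyclohexanones, driven by relief of cyclopentane strain. The six-membered ring arises by ring enlargement through a 1,2-shift (C1–C6 formed, C2–C6 broken, C1 inserted between C2 and C6), not by an end-to-end cyclisation. The new stereocentre C1 is controlled by the C2 configuration: in the chelate C6 lies over one face of the carbonyl only and migrates with retention, which should place the C1 hydroxyl cis to the C6 silyloxy group (1S). The step needs C6 and not the methylene C3 to migrate; an aluminium alkoxide is chosen because the shift is then driven by the alkoxide rather than by a cationic acceptor, a regime in which the carbon that better accommodates electron density should migrate, here the oxygen-substituted C6 (α-silyloxy, β-benzoyloxy), as oxygen-bearing carbons do in the metal-alkoxide ketol shifts of ketoses, yet this preference is the least secure element of the route. tert-Butoxide ligands cannot transfer hydride (no Meerwein–Ponndorf reduction), and the silyl ethers at C6 and C4 block retro-aldol cleavage of substrate and product.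

Step 9
Reactants: 11 [(1S,2S,3R,4R)-3-(benzoyloxy)-2,4-bis[(tert-butyldimethylsilyl)oxy]-1-hydroxy-6-oxocyclohexyl]methyl benzoate
Product: 12 [(1S,2S,3R,4R)-3-(benzoyloxy)-1,2,4-trihydroxy-6-oxocyclohexyl]methyl benzoate (CNP0127041.1)
Conditions: HF·pyridine, pyridine, THF, 0 °C → rt
Reagents that add atoms: none
Why: Fluoride cleaves both Si–O bonds (driven by Si–F bond formation), and the acidic, pyridine-buffered medium should avoid the benzoyl migration between the cis C4/C5 oxygens, the β-elimination of the C4 oxygen and the ketol drift that basic fluoride could cause.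

**Compound list**

1 | (R)-4-[(tert-butyldimethylsilyl)oxy]cyclopent-2-en-1-one | O=C1C=C[C@H](O[Si](C)(C)C(C)(C)C)C1 | starting material
2 | ethynylmagnesium bromide | C#C[Mg]Br | starting material
3 | (1S,4R)-4-[(tert-butyldimethylsilyl)oxy]-1-ethynylcyclopent-2-en-1-ol (major epimer) | C#C[C@@]1(O)C=C[C@H](O[Si](C)(C)C(C)(C)C)C1 | intermediate
4 | (5R)-5-[(tert-butyldimethylsilyl)oxy]-3-ethynylcyclopent-2-en-1-one | O=C1C=C(C#C)C[C@H]1O[Si](C)(C)C(C)(C)C | intermediate
5 | (1S,5R)-5-[(tert-butyldimethylsilyl)oxy]-3-ethynylcyclopent-2-en-1-ol | O[C@H]1C=C(C#C)C[C@H]1O[Si](C)(C)C(C)(C)C | intermediate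
6 | (1S,5R)-5-[(tert-butyldimethylsilyl)oxy]-3-ethynylcyclopent-2-en-1-yl benzoate | O=C(O[C@H]1C=C(C#C)C[C@H]1O[Si](C)(C)C(C)(C)C)c1ccccc1 | intermediate
7 | benzoic acid | OC(=O)c1ccccc1 | starting material
8 | 2-[(3S,4R)-3-(benzoyloxy)-4-[(tert-butyldimethylsilyl)oxy]cyclopent-1-en-1-yl]-2-oxoethyl benzoate | O=C(COC(=O)c1ccccc1)C1=C[C@H](OC(=O)c2ccccc2)[C@H](O[Si](C)(C)C(C)(C)C)C1 | intermediate
9 | 2-[(1R,2S,3S,4R)-3-(benzoyloxy)-4-[(tert-butyldimethylsilyl)oxy]-1,2-dihydroxycyclopentyl]-2-oxoethyl benzoate | O=C(COC(=O)c1ccccc1)[C@@]1(O)C[C@@H](O[Si](C)(C)C(C)(C)C)[C@@H](OC(=O)c2ccccc2)[C@@H]1O | intermediate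
10 | 2-[(1R,2S,3R,4R)-3-(benzoyloxy)-2,4-bis[(tert-butyldimethylsilyl)oxy]-1-hydroxycyclopentyl]-2-oxoethyl benzoate | O=C(COC(=O)c1ccccc1)[C@@]1(O)C[C@@H](O[Si](C)(C)C(C)(C)C)[C@@H](OC(=O)c2ccccc2)[C@@H]1O[Si](C)(C)C(C)(C)C | intermediate
11 | [(1S,2S,3R,4R)-3-(benzoyloxy)-2,4-bis[(tert-butyldimethylsilyl)oxy]-1-hydroxy-6-oxocyclohexyl]methyl benzoate | O=C(OC[C@@]1(O)C(=O)C[C@@H](O[Si](C)(C)C(C)(C)C)[C@@H](OC(=O)c2ccccc2)[C@@H]1O[Si](C)(C)C(C)(C)C)c1ccccc1 | intermediate
12 | [(1S,2S,3R,4R)-3-(benzoyloxy)-1,2,4-trihydroxy-6-oxocyclohexyl]methyl benzoate | O=C(OC[C@@]1(O)C(=O)C[C@@H](O)[C@@H](OC(=O)c2ccccc2)[C@@H]1O)c1ccccc1 | target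

Total step count: 9. Longest linear sequence: 9 steps (from 1).

**Steps most likely to fail**

Step 8. The ring methylene C3 may migrate in competition with C6 and give the regioisomeric 2-hydroxycyclohexanone. Loss of the syn chelate would erode the C1 configuration, and prolonged heating could eliminate the C4 silyloxy group from the product. Fallback: the C6 hydroxyl is left free, so the fallback sets out from diol 9 and omits step 7. With Al(OtBu)3 in toluene the C6 oxygen becomes an aluminium alkoxide β to the C1 carbonyl. The C2–C6 bond alone then carries an oxido donor and should be the bond that breaks, whether the shift stays concerted or runs through the aldol-type variant (retro-aldol, re-closure at C1) known from the ketol isomerisation of free ketoses to branched-chain sugars. This trades some stereochemical security at C6 for regiochemical security. The product would be the C4 mono-silyl ether of the target F1, which on treatment with HF·pyridine comes back to the route at 12.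

Step 5. A second N-oxide may over-oxidise the gold carbene to the keto aldehyde, or the gold catalyst may reorganise the conjugated enyne before benzoic acid captures the carbene. Fallback: the side chain is oxidised stepwise with classical chemistry. Setting out from 6, Markovnikov hydration of the alkyne (Ph3PAuNTf2, MeOH/H2O) should give the methyl ketone F2. Soft enolisation towards the methyl group (TMSOTf, Et3N) should give the 2-(trimethylsilyloxy)diene F3. Rubottom oxidation (mCPBA, NaHCO3, then citric acid) should give the hydroxyacetyl enone F4. Benzoylation (BzCl, pyridine) comes back to the route at 8.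

Step 6. Osmylation of the electron-poor, flanked alkene may be slow, and during a long reaction the sensitive dihydroxy ketone may drift by retro-aldol cleavage, premature ketol shift or benzoyl migration. Fallback: the alkene is osmylated while it is still the electron-richer enyne, and the glycolyl unit is built afterwards from the untouched alkyne. Setting out from 6, OsO4/NMO should give the propargylic diol F5 with the same facial course. TBSOTf/2,6-lutidine should give the C6 silyl ether F6. Semi-hydrogenation (H2, Pd/CaCO3 poisoned with Pb(OAc)2, quinoline) should give the vinyl carbinol F7. A second OsO4/NMO dihydroxylation should give the side-chain diol F8 as both C1 epimers. BzCl with 2,4,6-collidine at low temperature should give the primary benzoate F9. Dess–Martin oxidation of the secondary side-chain alcohol comes back to the route at 10, so that steps 5 to 7 are bypassed.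

**Further compounds**

F1 | step 8 | C4 mono-TBS ether of 12 (C6 hydroxyl free) | O=C(OC[C@@]1(O)C(=O)C[C@@H](O[Si](C)(C)C(C)(C)C)[C@@H](OC(=O)c2ccccc2)[C@@H]1O)c1ccccc1
F2 | step 5 | (1S,5R)-3-acetyl-5-[(tert-butyldimethylsilyl)oxy]cyclopent-2-en-1-yl benzoate | CC(=O)C1=C[C@H](OC(=O)c2ccccc2)[C@H](O[Si](C)(C)C(C)(C)C)C1
F3 | step 5 | (1S,5R)-5-[(tert-butyldimethylsilyl)oxy]-3-[1-(trimethylsilyloxy)ethenyl]cyclopent-2-en-1-yl benzoate | C=C(O[Si](C)(C)C)C1=C[C@H](OC(=O)c2ccccc2)[C@H](O[Si](C)(C)C(C)(C)C)C1
F4 | step 5 | (1S,5R)-5-[(tert-butyldimethylsilyl)oxy]-3-(hydroxyacetyl)cyclopent-2-en-1-yl benzoate | O=C(CO)C1=C[C@H](OC(=O)c2ccccc2)[C@H](O[Si](C)(C)C(C)(C)C)C1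
F5 | step 6 | ethynyl analogue of 9 (1-ethynylcyclopentane-1,2-diol with C5 benzoate and C4 TBS ether) | C#C[C@@]1(O)C[C@@H](O[Si](C)(C)C(C)(C)C)[C@@H](OC(=O)c2ccccc2)[C@@H]1O
F6 | step 6 | ethynyl analogue of 10 (C4,C6 bis-TBS ether of F5) | C#C[C@@]1(O)C[C@@H](O[Si](C)(C)C(C)(C)C)[C@@H](OC(=O)c2ccccc2)[C@@H]1O[Si](C)(C)C(C)(C)C
F7 | step 6 | vinyl analogue of 10 (1-ethenylcyclopentanol with C5 benzoate and C4,C6 TBS ethers) | C=C[C@@]1(O)C[C@@H](O[Si](C)(C)C(C)(C)C)[C@@H](OC(=O)c2ccccc2)[C@@H]1O[Si](C)(C)C(C)(C)C
F8 | step 6 | 1-(1,2-dihydroxyethyl)cyclopentanol from F7 (both side-chain epimers) | OCC(O)[C@@]1(O)C[C@@H](O[Si](C)(C)C(C)(C)C)[C@@H](OC(=O)c2ccccc2)[C@@H]1O[Si](C)(C)C(C)(C)C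
F9 | step 6 | primary benzoate of F8 (C1 alcohol corresponding to ketone 10, both epimers) | O=C(OCC(O)[C@@]1(O)C[C@@H](O[Si](C)(C)C(C)(C)C)[C@@H](OC(=O)c2ccccc2)[C@@H]1O[Si](C)(C)C(C)(C)C)c1ccccc1
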